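**Plan**

- Retrosynthetic cuts: C4'–OMe and C3'–OH (back to a C3'=C4' alkene in ring C), O1–C2 (ring B), C2–C3 (aldol), and C1'–C2' together with C5'–C6' (ring C, [4+2]).
- Enabling feature: C1' is a quaternary carbinol carbon whose ring neighbours C2' and C6' are plain methylenes, and the only other ring-C functionality sits on the adjacent pair C3'/C4'. Ring C is therefore the cyclohex-3-ene that buta-1,3-diene forms with a 2-oxyacrylate, C1' being the oxygenated acrylate carbon.
- Forward order: ring C first (step 4); the C2–C3 bond then joins it to ring A (bought as dihydroconiferyl alcohol); ring B closes through O1–C2; ring C is oxygenated last.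
- Stereochemistry: C1' from the lactic-acid-derived tert-butyl acetal (face selection in the cycloaddition). C2 and C3 from an Evans syn-aldol with (S)-4-benzyl-2-oxazolidinone, C2 being carried into ring B by two inversions. C3' and C4' from C1'–OH-directed epoxidation and trans-diaxial methanolysis.

Key step: step 4

Remark: locants follow the benzofuran (O1, C2, C3, C3a–C7a) and ring C (C1'–C6'; C1' carbinol, C3' CHOH, C4' CHOMe). TBS = tert-butyldimethylsilyl, TES = triethylsilyl, Ar = 2-(TBS-oxy)-3-methoxy-5-[3-(TBS-oxy)propyl]phenyl. The tertiary TES ether is assumed not to migrate to the neighbouring C2 oxygen under the mildly basic conditions of steps 15–17.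

**Route**

Step 1
Reactants: 1 (R)-lactic acid; 2 pivalaldehyde
Product: 3 (2R,5R)-2-tert-butyl-5-methyl-1,3-dioxolan-4-one (cis acetal)
Conditions: TsOH·H2O (cat.), H2SO4 (cat.), pentane, reflux, Dean–Stark; recrystallised from pentane/Et2O, −78 °C
Reagents that add atoms: none
Why: Acid-catalysed acetalisation with azeotropic water removal should give predominantly the cis-2,5-disubstituted dioxolanone, the lactate centre dictating the new acetal centre, and low-temperature crystallisation removes the trans isomer, which matters because the acetal carbon is the only stereocentre that survives step 3.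

Step 2
Reactants: 3 (2R,5R)-2-tert-butyl-5-methyl-1,3-dioxolan-4-one
Product: 4 (2S,5S)-5-bromo-2-tert-butyl-5-methyl-1,3-dioxolan-4-one (Br trans to tert-butyl)
Conditions: NBS, AIBN (cat.), PhCF3, reflux
Reagents that add atoms: N-bromosuccinimide, O=C1CCC(=O)N1Br
Why: Wohl–Ziegler radical bromination in which the tertiary captodative C5–H (flanked by ring oxygen and carbonyl) is abstracted selectively and bromine is delivered to the planar radical on the face away from tert-butyl, a centre that is erased again in step 3.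

Step 3
Reactants: 4 (2S,5S)-5-bromo-2-tert-butyl-5-methyl-1,3-dioxolan-4-one
Product: 5 (R)-2-tert-butyl-5-methylene-1,3-dioxolan-4-one
Conditions: Et3N, Et2O, 0 °C to rt; distilled and stored cold over BHT
Reagents that add atoms: none
Why: E2 dehydrobromination of the tertiary α-bromo lactone can only take a proton from the methyl group, which gives the exocyclic captodative alkene without touching the acetal stereocentre.

Step 4
Reactants: 5 (R)-2-tert-butyl-5-methylene-1,3-dioxolan-4-one; 6 buta-1,3-diene
Product: 7 (2R,5S)-2-tert-butyl-1,3-dioxaspiro[4.5]dec-7-en-4-one (spiro C5 = C1'; ring C as cyclohex-3-ene)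
Conditions: buta-1,3-diene (5 equiv), toluene, BHT (cat.), sealed tube, 90 °C
Reagents that add atoms: none
Why: A concerted, suprafacial normal-demand [4+2] cycloaddition joins the s-cis diene to the exocyclic captodative alkene of 5 and forms C1'–C2' and C5'–C6' in one event. The closest known reaction type is the thermal Diels–Alder reaction of 2-alkyl-5-methylene-1,3-dioxolan-4-ones with 1,3-dienes, which is known to be strongly face-selective. Ring C closes as a six-membered carbocycle by cycloaddition, both new σ-bonds arising on the same face of the dienophile and the C3'=C4' alkene being left in place for later oxygenation. The single new stereocentre C1' is controlled by the acetal carbon: the diene adds to the alkene face opposite the tert-butyl group, so C2' ends trans and C6' cis to tert-butyl. Only π-facial selectivity is needed, because the symmetric diene removes any regiochemical or endo/exo question, and it is secured by the tert-butyl group shielding one face of the nearly planar dioxolanone. The radical inhibitor is there to keep the polymerisation-prone alkene available for the cycloaddition.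

Step 5
Reactants: 7 (2R,5S)-2-tert-butyl-1,3-dioxaspiro[4.5]dec-7-en-4-one
Product: 8 methyl (S)-1-hydroxycyclohex-3-ene-1-carboxylate
Conditions: NaOMe (0.2 equiv), MeOH, 0 °C to rt
Reagents that add atoms: methanol, CO
Why: Methoxide transesterification of the acylal-type lactone opens the ring to a hemiacetal alkoxide that expels pivalaldehyde, unmasking the tertiary α-hydroxy ester while the quaternary C1' cannot epimerise.

Step 6
Reactants: 8 methyl (S)-1-hydroxycyclohex-3-ene-1-carboxylate
Product: 9 methyl (S)-1-[(triethylsilyl)oxy]cyclohex-3-ene-1-carboxylate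
Conditions: Et3SiOTf, 2,6-lutidine, CH2Cl2, 0 °C to rt
Reagents that add atoms: triethylsilyl triflate, CC[Si](CC)(CC)OS(=O)(=O)C(F)(F)F
Why: Silyl triflate/lutidine silylation is the standard way to cap a hindered tertiary alcohol, and the triethylsilyl ether should survive hydride, boron-enolate and sulfonylation conditions yet fall to mild acid later while an aryl silyl ether stays.

Step 7
Reactants: 9 methyl (S)-1-[(triethylsilyl)oxy]cyclohex-3-ene-1-carboxylate
Product: 10 (S)-1-[(triethylsilyl)oxy]cyclohex-3-ene-1-carbaldehyde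
Conditions: i-Bu2AlH (1.1 equiv), CH2Cl2, −78 °C; aq. potassium sodium tartrate
Reagents that add atoms: none
Why: Partial ester reduction, in which the aluminium hemiacetal of this hindered α-silyloxy ester is stable at −78 °C and collapses only on work-up, giving a non-enolisable aldehyde whose C1' centre is not at risk.

Step 8
Reactants: 11 dihydroconiferyl alcohol, 4-(3-hydroxypropyl)-2-methoxyphenol
Product: 12 3-[4-(allyloxy)-3-methoxyphenyl]propan-1-ol
Conditions: allyl bromide, K2CO3, acetone, reflux
Reagents that add atoms: allyl bromide, C=CCBr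
Why: Williamson etherification in which carbonate deprotonates only the phenol, so the primary alcohol remains free.

Step 9
Reactants: 12 3-[4-(allyloxy)-3-methoxyphenyl]propan-1-ol
Product: 13 2-allyl-4-(3-hydroxypropyl)-6-methoxyphenol
Conditions: N,N-diethylaniline, 200 °C
Reagents that add atoms: none
Why: Aromatic Claisen rearrangement ([3,3]-sigmatropic shift then tautomerisation) moves the allyl group to the only free ortho position, the carbon that becomes C3a.

Step 10
Reactants: 13 2-allyl-4-(3-hydroxypropyl)-6-methoxyphenol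
Product: 14 bis-TBS ether of 13, tert-butyl{2-allyl-4-[3-(TBS-oxy)propyl]-6-methoxyphenoxy}dimethylsilane
Conditions: TBSCl (2.5 equiv), imidazole, DMF, rt
Reagents that add atoms: tert-butyldimethylsilyl chloride, CC(C)(C)[Si](C)(C)Cl
Why: Standard imidazole-mediated silylation caps the phenol and the primary alcohol in one operation, the aryl silyl ether (acid-stable, base-labile) being the group that later times the closure of ring B.

Step 11
Reactants: 14 bis-TBS ether of 13
Product: 15 2-Ar-acetaldehyde
Conditions: OsO4 (2 mol %), NaIO4 (4 equiv), 2,6-lutidine, dioxane/H2O, rt; used crude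
Reagents that add atoms: osmium tetroxide, O=[Os](=O)(=O)=O; sodium periodate (terminal oxidant that re-supplies the oxygen), [Na+].[O-]I(=O)(=O)=O
Why: Lemieux–Johnson cleavage (osmylation of the terminal alkene then periodate scission of the diol) shortens the allyl group to the two-carbon aldehyde, the trisubstituted arene and the silyl ethers being inert and lutidine suppressing over-oxidation.

Step 12
Reactants: 15 2-Ar-acetaldehyde
Product: 16 2-Ar-acetic acid
Conditions: NaClO2, NaH2PO4, 2-methyl-2-butene, t-BuOH/H2O, 0 °C to rt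
Reagents that add atoms: sodium chlorite, [Na+].[O-]Cl=O
Why: Pinnick oxidation converts the sensitive arylacetaldehyde into the acid under buffered conditions, the alkene scavenger removing hypochlorous acid before it can chlorinate the electron-rich ring.

Step 13
Reactants: 16 2-Ar-acetic acid; 17 (S)-4-benzyl-1,3-oxazolidin-2-one
Product: 19 (S)-4-benzyl-3-(2-Ar-acetyl)-1,3-oxazolidin-2-one, via mixed pivalic anhydride 18 (not isolated)
Conditions: t-BuCOCl, Et3N, THF, −20 °C; then LiCl, 17, −20 °C to rt
Reagents that add atoms: none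
Why: N-Acylation of the oxazolidinone through the mixed pivalic anhydride (LiCl/Et3N variant), attack occurring at the less hindered arylacetyl carbonyl.

Step 14
Reactants: 19 (S)-4-benzyl-3-(2-Ar-acetyl)-1,3-oxazolidin-2-one; 10 (S)-1-[(triethylsilyl)oxy]cyclohex-3-ene-1-carbaldehyde
Product: 21 (S)-4-benzyl-3-[(2S,3S)-2-Ar-3-hydroxy-3-{(S)-1-[(triethylsilyl)oxy]cyclohex-3-en-1-yl}propanoyl]-1,3-oxazolidin-2-one, via Z boron enolate 20 (not isolated)
Conditions: n-Bu2BOTf, i-Pr2NEt, CH2Cl2, −78 to 0 °C; then 10, −78 to 0 °C; pH 7 buffer, MeOH, H2O2, 0 °C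
Reagents that add atoms: none
Why: Evans syn-aldol in which soft enolisation gives the Z boron enolate, which adds through a chair Zimmerman–Traxler transition state on the enolate face away from the benzyl group of the (S)-auxiliary and so sets C3 and the C2 carbinol in the syn relation, under reagent control because the aldehyde's α-centre C1' carries two nearly equivalent ring methylenes.

Step 15
Reactants: 21 syn-aldol adduct
Product: 22 (2R,3S)-2-Ar-3-{(S)-1-[(triethylsilyl)oxy]cyclohex-3-en-1-yl}propane-1,3-diol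
Conditions: LiBH4, H2O (1.1 equiv), Et2O/THF, 0 °C
Reagents that add atoms: none
Why: Reductive auxiliary cleavage in which hydride attacks the exocyclic imide carbonyl to give the primary alcohol and release the recoverable oxazolidinone, low temperature limiting retro-aldol cleavage and silyl migration, with no stereocentre touched.

Step 16
Reactants: 22 1,3-diol
Product: 23 (1S,2R)-2-Ar-3-(TBS-oxy)-1-{(S)-1-[(triethylsilyl)oxy]cyclohex-3-en-1-yl}propan-1-ol
Conditions: TBSCl (1.1 equiv), imidazole, CH2Cl2, 0 °C
Reagents that add atoms: tert-butyldimethylsilyl chloride, CC(C)(C)[Si](C)(C)Cl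
Why: Silyl chlorides discriminate sharply between a primary hydroxyl and the secondary one wedged between C1' and C3, so only the C3 hydroxymethyl group is capped.

Step 17
Reactants: 23 mono-protected diol
Product: 24 methanesulfonate of 23 at the C2 oxygen
Conditions: MsCl, Et3N, DMAP (cat.), CH2Cl2, 0 °C to rt
Reagents that add atoms: methanesulfonyl chloride, CS(=O)(=O)Cl
Why: Sulfonylation by way of sulfene tolerates the hindered C2 hydroxyl and breaks no bond to carbon, so C2 keeps its configuration and becomes the leaving-group carbon.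

Step 18
Reactants: 24 C2 mesylate
Product: 28 3-{(2S,3R)-2-[(S)-1-hydroxycyclohex-3-en-1-yl]-3-(hydroxymethyl)-7-methoxy-2,3-dihydro-1-benzofuran-5-yl}propan-1-ol, via hydroxy mesylate 25 (not isolated), via spiro-epoxide silyl ether 26 (not isolated), via epoxy phenol 27 (not isolated)
Conditions: TsOH·H2O (0.2 equiv), MeOH/CH2Cl2, 0 °C to rt; then K2CO3 (6 equiv), MeOH, 0 to 40 °C
Reagents that add atoms: none
Why: Acidic methanolysis strips the alkyl silyl ethers but not the aryl one, then carbonate first closes the tertiary C1' alkoxide onto C2 (intramolecular Williamson reaction, 3-exo-tet, inversion) and only afterwards frees the phenoxide, whose 5-exo-tet opening of the epoxide at C2 (second inversion, the known base-mediated cyclisation of epoxidised ortho-prenylphenols to 2-(1-hydroxyalkyl)dihydrobenzofurans) builds ring B with net retention at C2 and hence the 2,3-trans arrangement.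

Step 19
Reactants: 28 dihydrobenzofuran triol
Product: 29 (1S,3S,6R)-3-[(2S,3R)-3-(hydroxymethyl)-5-(3-hydroxypropyl)-7-methoxy-2,3-dihydro-1-benzofuran-2-yl]-7-oxabicyclo[4.1.0]heptan-3-ol (oxirane cis to C1'–OH)
Conditions: VO(acac)2 (5 mol %), t-BuOOH, CH2Cl2, 0 °C to rt
Reagents that add atoms: tert-butyl hydroperoxide, CC(C)(C)OO
Why: Hydroxyl-directed vanadium-catalysed epoxidation in which, with the bulky C1' substituent equatorial, the axial tertiary homoallylic C1' hydroxyl binds the vanadium peroxide and delivers oxygen to its own face of the C3'=C4' alkene, while the primary alcohols and the arene are not oxidised.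

Step 20
Reactants: 29 cis-epoxy triol
Product: 30 (1S,3S,4S)-1-[(2S,3R)-3-(hydroxymethyl)-5-(3-hydroxypropyl)-7-methoxy-2,3-dihydro-1-benzofuran-2-yl]-4-methoxycyclohexane-1,3-diol
Conditions: Yb(OTf)3 (10 mol %), MeOH, rt
Reagents that add atoms: methanol, CO
Why: Lewis-acid-catalysed epoxide alcoholysis under Fürst–Plattner control, in which the half-chair that keeps the large C1' substituent equatorial and lets the axial C1' hydroxyl and the oxirane chelate the metal is attacked by methanol at C4' (the carbon farther from the electron-withdrawing C1' oxygen) anti to the oxirane, giving the trans-diaxial product with C3'–OH cis and C4'–OMe trans to C1'–OH.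

**Compound list**

1 | (R)-lactic acid | C[C@@H](O)C(=O)O | starting material
2 | pivalaldehyde | CC(C)(C)C=O | starting material
3 | (2R,5R)-2-tert-butyl-5-methyl-1,3-dioxolan-4-one | O=C1O[C@H](C(C)(C)C)O[C@@H]1C | intermediate
4 | (2S,5S)-5-bromo-2-tert-butyl-5-methyl-1,3-dioxolan-4-one | O=C1O[C@H](C(C)(C)C)O[C@@]1(C)Br | intermediate
5 | (R)-2-tert-butyl-5-methylene-1,3-dioxolan-4-one | O=C1O[C@H](C(C)(C)C)OC1=C | intermediate
6 | buta-1,3-diene | C=CC=C | starting material
7 | (2R,5S)-2-tert-butyl-1,3-dioxaspiro[4.5]dec-7-en-4-one | O=C1O[C@H](C(C)(C)C)O[C@@]12CC=CCC2 | intermediate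
8 | methyl (S)-1-hydroxycyclohex-3-ene-1-carboxylate | COC(=O)[C@@]1(O)CC=CCC1 | intermediate
9 | methyl (S)-1-[(triethylsilyl)oxy]cyclohex-3-ene-1-carboxylate | COC(=O)[C@@]1(O[Si](CC)(CC)CC)CC=CCC1 | intermediate
10 | (S)-1-[(triethylsilyl)oxy]cyclohex-3-ene-1-carbaldehyde | O=C[C@@]1(O[Si](CC)(CC)CC)CC=CCC1 | intermediate
11 | dihydroconiferyl alcohol, 4-(3-hydroxypropyl)-2-methoxyphenol | COc1cc(CCCO)ccc1O | starting material
12 | 3-[4-(allyloxy)-3-methoxyphenyl]propan-1-ol | COc1cc(CCCO)ccc1OCC=C | intermediate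
13 | 2-allyl-4-(3-hydroxypropyl)-6-methoxyphenol | COc1cc(CCCO)cc(CC=C)c1O | intermediate
14 | tert-butyl{2-allyl-4-[3-(TBS-oxy)propyl]-6-methoxyphenoxy}dimethylsilane | COc1cc(CCCO[Si](C)(C)C(C)(C)C)cc(CC=C)c1O[Si](C)(C)C(C)(C)C | intermediate
15 | 2-{2-(TBS-oxy)-3-methoxy-5-[3-(TBS-oxy)propyl]phenyl}acetaldehyde | COc1cc(CCCO[Si](C)(C)C(C)(C)C)cc(CC=O)c1O[Si](C)(C)C(C)(C)C | intermediate
16 | 2-{2-(TBS-oxy)-3-methoxy-5-[3-(TBS-oxy)propyl]phenyl}acetic acid | COc1cc(CCCO[Si](C)(C)C(C)(C)C)cc(CC(=O)O)c1O[Si](C)(C)C(C)(C)C | intermediate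
17 | (S)-4-benzyl-1,3-oxazolidin-2-one | O=C1N[C@@H](Cc2ccccc2)CO1 | starting material
18 | mixed anhydride of 16 with pivalic acid (formed in the flask) | COc1cc(CCCO[Si](C)(C)C(C)(C)C)cc(CC(=O)OC(=O)C(C)(C)C)c1O[Si](C)(C)C(C)(C)C | intermediate
19 | (S)-4-benzyl-3-(2-Ar-acetyl)-1,3-oxazolidin-2-one | COc1cc(CCCO[Si](C)(C)C(C)(C)C)cc(CC(=O)N2[C@@H](Cc3ccccc3)COC2=O)c1O[Si](C)(C)C(C)(C)C | intermediate
20 | Z di-n-butylboron enolate of 19 (formed in the flask) | COc1cc(CCCO[Si](C)(C)C(C)(C)C)cc(/C=C(\OB(CCCC)CCCC)N2[C@@H](Cc3ccccc3)COC2=O)c1O[Si](C)(C)C(C)(C)C | intermediate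
21 | (S)-4-benzyl-3-[(2S,3S)-2-Ar-3-hydroxy-3-{(S)-1-[(triethylsilyl)oxy]cyclohex-3-en-1-yl}propanoyl]-1,3-oxazolidin-2-one | COc1cc(CCCO[Si](C)(C)C(C)(C)C)cc([C@H](C(=O)N2[C@@H](Cc3ccccc3)COC2=O)[C@H](O)[C@]4(O[Si](CC)(CC)CC)CCC=CC4)c1O[Si](C)(C)C(C)(C)C | intermediate
22 | (2R,3S)-2-Ar-3-{(S)-1-[(triethylsilyl)oxy]cyclohex-3-en-1-yl}propane-1,3-diol | COc1cc(CCCO[Si](C)(C)C(C)(C)C)cc([C@H](CO)[C@H](O)[C@]4(O[Si](CC)(CC)CC)CCC=CC4)c1O[Si](C)(C)C(C)(C)C | intermediate
23 | (1S,2R)-2-Ar-3-(TBS-oxy)-1-{(S)-1-[(triethylsilyl)oxy]cyclohex-3-en-1-yl}propan-1-ol | COc1cc(CCCO[Si](C)(C)C(C)(C)C)cc([C@H](CO[Si](C)(C)C(C)(C)C)[C@H](O)[C@]4(O[Si](CC)(CC)CC)CCC=CC4)c1O[Si](C)(C)C(C)(C)C | intermediate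
24 | (1S,2R)-2-Ar-3-(TBS-oxy)-1-{(S)-1-[(triethylsilyl)oxy]cyclohex-3-en-1-yl}propyl methanesulfonate | COc1cc(CCCO[Si](C)(C)C(C)(C)C)cc([C@H](CO[Si](C)(C)C(C)(C)C)[C@H](OS(C)(=O)=O)[C@]4(O[Si](CC)(CC)CC)CCC=CC4)c1O[Si](C)(C)C(C)(C)C | intermediate
25 | (1S,2R)-2-[2-(TBS-oxy)-5-(3-hydroxypropyl)-3-methoxyphenyl]-3-hydroxy-1-[(S)-1-hydroxycyclohex-3-en-1-yl]propyl methanesulfonate (formed in the flask) | COc1cc(CCCO)cc([C@H](CO)[C@H](OS(C)(=O)=O)[C@]4(O)CCC=CC4)c1O[Si](C)(C)C(C)(C)C | intermediate
26 | (R)-2-[2-(TBS-oxy)-5-(3-hydroxypropyl)-3-methoxyphenyl]-2-[(2R,3S)-1-oxaspiro[2.5]oct-5-en-2-yl]ethan-1-ol (formed in the flask) | COc1cc(CCCO)cc([C@H](CO)[C@H]4O[C@]45CCC=CC5)c1O[Si](C)(C)C(C)(C)C | intermediate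
27 | 2-{(R)-2-hydroxy-1-[(2R,3S)-1-oxaspiro[2.5]oct-5-en-2-yl]ethyl}-4-(3-hydroxypropyl)-6-methoxyphenol (formed in the flask) | COc1cc(CCCO)cc([C@H](CO)[C@H]4O[C@]45CCC=CC5)c1O | intermediate
28 | 3-{(2S,3R)-2-[(S)-1-hydroxycyclohex-3-en-1-yl]-3-(hydroxymethyl)-7-methoxy-2,3-dihydro-1-benzofuran-5-yl}propan-1-ol | COc1cc(CCCO)cc2c1O[C@H]([C@]1(O)CCC=CC1)[C@H]2CO | intermediate
29 | (1S,3S,6R)-3-[(2S,3R)-3-(hydroxymethyl)-5-(3-hydroxypropyl)-7-methoxy-2,3-dihydro-1-benzofuran-2-yl]-7-oxabicyclo[4.1.0]heptan-3-ol | COc1cc(CCCO)cc2c1O[C@H]([C@]1(O)CC[C@H]3O[C@H]3C1)[C@H]2CO | intermediate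
30 | (1S,3S,4S)-1-[(2S,3R)-3-(hydroxymethyl)-5-(3-hydroxypropyl)-7-methoxy-2,3-dihydro-1-benzofuran-2-yl]-4-methoxycyclohexane-1,3-diol | COc1cc(CCCO)cc2c1O[C@H]([C@]1(O)CC[C@H](OC)[C@@H](O)C1)[C@H]2CO | target

**Count**

Total step count: 20. Longest linear sequence: 14 steps (steps 1–7, then 14–20). The ring-A branch (steps 8–13) joins at step 14.

**Steps most likely to fail**

Step 14 (aldol). The boron enolate of the ortho-substituted α-aryl imide may add only slowly to the α-quaternary aldehyde, and retro-aldol equilibration of the crowded adduct may erode conversion and the syn relation. The fallback changes enolate metal, auxiliary and cleavage. It sets out from acid 16, which is coupled (EDC, DMAP, CH2Cl2) with (S)-4-benzyl-1,3-thiazolidine-2-thione to give the N-acyl thiazolidinethione F1. Its chlorotitanium enolate (TiCl4, i-Pr2NEt, N-methyl-2-pyrrolidinone, CH2Cl2, 0 °C) activates the hindered aldehyde 10 more strongly and should give the same syn adduct as its thioimide F2. The thioimide is reduced off by NaBH4 at 0 °C, conditions mild enough to spare the adduct from fragmentation, and this returns to the route at diol 22.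

Step 18 (ring-B closure). The order of events may be lost: early release of the phenoxide with direct displacement of the mesylate (wrong C2 configuration), opening of the epoxide at C1' to a six-membered ether, or base-induced elimination of the mesylate. The fallback closes the other C–O bond of ring B, so that C2 is never substituted and the aldol oxygen becomes O1. It sets out from 23: K2CO3 in MeOH at rt removes only the aryl silyl group to give phenol F3, and PhNTf2/Cs2CO3 converts it into aryl triflate F4 while the hindered C2 hydroxyl stays free. Intramolecular palladium-catalysed aryl ether formation of Buchwald–Hartwig type (Pd(OAc)2, a bulky di-tert-butyl(biaryl)phosphine, Cs2CO3, toluene, 80 °C) then joins the C2 oxygen to C7a with retention at C2 and gives the silyl-protected dihydrobenzofuran F5. n-Bu4NF removes the three silyl groups and the sequence comes back to the route at triol 28.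

Step 4 (cycloaddition). Radical polymerisation of the captodative alkene may outrun cycloaddition with the volatile, only moderately reactive diene, and any acetal epimerisation during the bromination stage would leak through as lower optical purity at C1'. The fallback makes the same two bonds to C1' by ionic steps under the same acetal control and closes the ring by metathesis. It sets out from pivalaldehyde 2, which is condensed as in step 1 with commercial (S)-2-hydroxypent-4-enoic acid (C=CC[C@H](O)C(=O)O) to give the cis acetal (2S,5S)-5-allyl-2-tert-butyl-1,3-dioxolan-4-one F6. Its lithium enolate (LiN(i-Pr)2, THF/DMPU, −78 °C) is alkylated with 4-iodobut-1-ene on the face opposite tert-butyl (self-regeneration of the stereocentre), giving (2S,5S)-5-allyl-5-(but-3-en-1-yl)-2-tert-butyl-1,3-dioxolan-4-one F7. Ring-closing metathesis with second-generation Grubbs catalyst (CH2Cl2, 40 °C) forms C3'=C4' and gives (2S,5S)-2-tert-butyl-1,3-dioxaspiro[4.5]dec-7-en-4-one F8, the acetal epimer of 7 with the same spiro configuration. Methanolysis as in step 5 returns to the route at hydroxy ester 8.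

**Further compounds**

F1 | step 14 | (S)-4-benzyl-3-(2-Ar-acetyl)-1,3-thiazolidine-2-thione | COc1cc(CCCO[Si](C)(C)C(C)(C)C)cc(CC(=O)N2[C@@H](Cc3ccccc3)CSC2=S)c1O[Si](C)(C)C(C)(C)C
F2 | step 14 | (S)-4-benzyl-3-[(2S,3S)-2-Ar-3-hydroxy-3-{(S)-1-[(triethylsilyl)oxy]cyclohex-3-en-1-yl}propanoyl]-1,3-thiazolidine-2-thione | COc1cc(CCCO[Si](C)(C)C(C)(C)C)cc([C@H](C(=O)N2[C@@H](Cc3ccccc3)CSC2=S)[C@H](O)[C@]4(O[Si](CC)(CC)CC)CCC=CC4)c1O[Si](C)(C)C(C)(C)C
F3 | step 18 | 2-{(1S,2R)-3-(TBS-oxy)-1-hydroxy-1-[(S)-1-(triethylsilyloxy)cyclohex-3-en-1-yl]propan-2-yl}-6-methoxy-4-[3-(TBS-oxy)propyl]phenol | COc1cc(CCCO[Si](C)(C)C(C)(C)C)cc([C@H](CO[Si](C)(C)C(C)(C)C)[C@H](O)[C@]4(O[Si](CC)(CC)CC)CCC=CC4)c1O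
F4 | step 18 | aryl trifluoromethanesulfonate of F3 | COc1cc(CCCO[Si](C)(C)C(C)(C)C)cc([C@H](CO[Si](C)(C)C(C)(C)C)[C@H](O)[C@]4(O[Si](CC)(CC)CC)CCC=CC4)c1OS(=O)(=O)C(F)(F)F
F5 | step 18 | (2S,3R)-3-[(TBS-oxy)methyl]-7-methoxy-5-[3-(TBS-oxy)propyl]-2-{(S)-1-[(triethylsilyl)oxy]cyclohex-3-en-1-yl}-2,3-dihydro-1-benzofuran | COc1cc(CCCO[Si](C)(C)C(C)(C)C)cc2c1O[C@H]([C@]1(O[Si](CC)(CC)CC)CCC=CC1)[C@H]2CO[Si](C)(C)C(C)(C)C
F6 | step 4 | (2S,5S)-5-allyl-2-tert-butyl-1,3-dioxolan-4-one | O=C1O[C@@H](C(C)(C)C)O[C@H]1CC=C
F7 | step 4 | (2S,5S)-5-allyl-5-(but-3-en-1-yl)-2-tert-butyl-1,3-dioxolan-4-one | O=C1O[C@@H](C(C)(C)C)O[C@@]1(CCC=C)CC=C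
F8 | step 4 | (2S,5S)-2-tert-butyl-1,3-dioxaspiro[4.5]dec-7-en-4-one | O=C1O[C@@H](C(C)(C)C)O[C@@]12CC=CCC2
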